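**Retrosynthetic overview**
1. Target 18 ⇒ angelic acid 16 + (S)-benzylic alcohol 15 (ester C–O bond); 15 ⇒ aryl methyl ketone 14 by asymmetric transfer hydrogenation.
2. 14 ⇒ cis-fused tricyclic α-methylene lactone 9 (lactone opened to the methyl ester, C3–OH acetylated); the lactone carries the cis C2/C3 relationship.
3. Key disconnection: the O1–C2 aryl ether bond of the dihydrofuran ring ⇒ phenol lactone 8, closed by a dehydrogenative allylic C–H etherification that sets C2.
4. 8 ⇒ 5-acetylsalicylaldehyde 3 + methyl 2-(bromomethyl)acrylate 4 (catalytic asymmetric 2-(methoxycarbonyl)allylation sets C3); 3 ⇒ salicylaldehyde 1 + acetyl chloride 2.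
5. Ring order: benzene ring bought; γ-lactone ring formed first (step 2); dihydrofuran ring second (step 3); lactone ring then opened (step 4).

The target is (2S,3S) in the ring (2,3-cis) and (S) at the side-chain carbinol; the angelate is (Z).

Assumption: in step 2 the (R,R) ligand antipode is taken to deliver the allyl group to the Re face of the aldehyde; if a test run gives the (S)-lactone, the (S,S) ligand is used and nothing else changes.

**Step 1**
Reactants: 1 salicylaldehyde; 2 acetyl chloride
Product: 3 5-acetyl-2-hydroxybenzaldehyde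
Conditions: AcCl (1.3 equiv), AlCl3 (3.5 equiv), CH2Cl2, 0 °C to reflux; aq. HCl
Reagents that add atoms: acetyl chloride 2, CC(=O)Cl
Why: Friedel–Crafts acylation, in which the aluminium phenoxide directs the acylium ion para to oxygen (C5, also meta to the deactivating formyl group), as in the familiar haloacetylation of salicylaldehyde; no stereocentre is formed.

**Step 2**
Reactants: 3 5-acetyl-2-hydroxybenzaldehyde; 4 methyl 2-(bromomethyl)acrylate
Product: 8 (R)-5-(5-acetyl-2-hydroxyphenyl)-3-methylenedihydrofuran-2(3H)-one, via aryl silyl ether 5 (not isolated), via bis-silyl adduct 6 (not isolated), via hydroxy ester 7 (not isolated)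
Conditions: CrCl2 (10 mol%), (R,R)-1,8-bis(4-isopropyl-2-oxazolinyl)-3,6-diphenylcarbazole (12 mol%), Mn (2 equiv), TMSCl (2.5 equiv), iPr2NEt (1.5 equiv), THF, rt; then 1 M HCl, THF, rt; TsOH·H2O (10 mol%), CH2Cl2, rt
Reagents that add atoms: methyl 2-(bromomethyl)acrylate 4, C=C(CBr)C(=O)OC
Why: Catalytic asymmetric Nozaki–Hiyama–Kishi-type 2-(alkoxycarbonyl)allylation, in which the ligand-bound allylchromium adds to the aldehyde (not the aryl ketone) through a closed six-membered transition state on the Re face to set the (R) carbinol (the future C3), while excess TMSCl/iPr2NEt masks the phenol in situ and turns chromium over, and the acid work-up desilylates and lactonises the γ-hydroxy ester.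

**Step 3**
Reactants: 8 (R)-5-(5-acetyl-2-hydroxyphenyl)-3-methylenedihydrofuran-2(3H)-one
Product: 9 (3aS,8bS)-7-acetyl-3-methylene-3a,8b-dihydrofuro[3,2-b]benzofuran-2(3H)-one
Conditions: Pd(OAc)2 (10 mol%), 1,2-bis(phenylsulfinyl)ethane (10 mol%), (salen)CrCl (10 mol%), 2,6-dimethyl-1,4-benzoquinone (2 equiv), 1,2-dichloroethane, 45 °C
Reagents that add atoms: none
Why: Proposed new method: dehydrogenative intramolecular allylic C–H etherification of an α-methylene-γ-butyrolactone, in which sulfoxide-ligated divalent palladium binds the exocyclic alkene on the face away from the aryl group, acetate-assisted cleavage of a ring C4–H gives a 2-acyl-π-allylpalladium species, the tethered phenol attacks its ring terminus from the aryl face (5-exo, anti to palladium) and the quinone reoxidises zerovalent palladium; because a trans-fused 5/5 system is not attainable, the new C–O bond can only form cis to the aryl group on the lactone, so the (R) centre sets C2 as (S); the closest known reactions are the palladium/bis-sulfoxide allylic C–H etherification of terminal olefins to chromans and the stoichiometric allylic palladation of methylenecycloalkanes.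

**Step 4**
Reactants: 9 (3aS,8bS)-7-acetyl-3-methylene-3a,8b-dihydrofuro[3,2-b]benzofuran-2(3H)-one; 10 iodomethane; 11 acetic anhydride
Product: 14 methyl 2-[(2S,3S)-3-acetoxy-5-acetyl-2,3-dihydrobenzofuran-2-yl]acrylate, via lithium carboxylate 12 (not isolated), via ring-opened hydroxy ester 13 (not isolated)
Conditions: LiOH·H2O (1.1 equiv), THF/H2O, 0 °C; concentrate; MeI (3 equiv), DMF, rt; then Ac2O, pyridine, 0 °C to rt
Reagents that add atoms: lithium hydroxide, [Li+].[OH-]; iodomethane 10, CI; acetic anhydride 11, CC(=O)OC(C)=O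
Why: Lactone saponification, SN2 methylation of the carboxylate and O-acetylation, in which hydroxide attacks the strained lactone carbonyl faster than it adds to the acrylate, the carboxylate is methylated under neutral conditions and DMAP-free acetylation caps the C3 hydroxyl before it can relactonise or the aryl allyl ether can be opened by a nucleophilic catalyst; no bond at C2 or C3 is broken, so the cis (2S,3S) relationship is kept.

**Step 5**
Reactants: 14 methyl 2-[(2S,3S)-3-acetoxy-5-acetyl-2,3-dihydrobenzofuran-2-yl]acrylate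
Product: 15 methyl 2-[(2S,3S)-3-acetoxy-5-[(1S)-1-hydroxyethyl]-2,3-dihydrobenzofuran-2-yl]acrylate
Conditions: RuCl[(S,S)-TsDPEN](p-cymene) (1 mol%), HCO2H/Et3N (5:2), EtOAc, rt
Reagents that add atoms: none
Why: Noyori asymmetric transfer hydrogenation, in which the (S,S)-TsDPEN ruthenium hydride reduces aryl methyl ketones to (S)-1-arylethanols through the CH/π-controlled outer-sphere transition state and leaves the esters and the simple acrylate C=C untouched.

**Step 6**
Reactants: 15 methyl 2-[(2S,3S)-3-acetoxy-5-[(1S)-1-hydroxyethyl]-2,3-dihydrobenzofuran-2-yl]acrylate; 16 angelic acid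
Product: 18 methyl 2-[(2S,3S)-3-acetoxy-5-[(1S)-1-{[(Z)-2-methylbut-2-enoyl]oxy}ethyl]-2,3-dihydrobenzofuran-2-yl]acrylate, via mixed anhydride 17 (not isolated)
Conditions: 16, 2,4,6-trichlorobenzoyl chloride, Et3N, toluene, rt; then 15, toluene, 75 °C
Reagents that add atoms: angelic acid 16, C/C=C(/C)C(=O)O
Why: Yamaguchi-type esterification through the mixed anhydride without DMAP, in which the alcohol attacks the less hindered angeloyl carbonyl so that the carbinol C–O bond is untouched (S retained), and the absence of a nucleophilic catalyst avoids both angelate-to-tiglate isomerisation and SN2' opening of the aryl allyl ether.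

**Compound list**
1 | salicylaldehyde | O=Cc1ccccc1O | starting material
2 | acetyl chloride | CC(=O)Cl | starting material
3 | 5-acetyl-2-hydroxybenzaldehyde | CC(=O)c1ccc(O)c(C=O)c1 | intermediate
4 | methyl 2-(bromomethyl)acrylate | C=C(CBr)C(=O)OC | starting material
5 | 5-acetyl-2-(trimethylsilyloxy)benzaldehyde | CC(=O)c1ccc(O[Si](C)(C)C)c(C=O)c1 | intermediate
6 | methyl (4R)-4-[5-acetyl-2-(trimethylsilyloxy)phenyl]-2-methylene-4-(trimethylsilyloxy)butanoate | C=C(C[C@@H](O[Si](C)(C)C)c1cc(C(C)=O)ccc1O[Si](C)(C)C)C(=O)OC | intermediate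
7 | methyl (4R)-4-(5-acetyl-2-hydroxyphenyl)-4-hydroxy-2-methylenebutanoate | C=C(C[C@@H](O)c1cc(C(C)=O)ccc1O)C(=O)OC | intermediate
8 | (R)-5-(5-acetyl-2-hydroxyphenyl)-3-methylenedihydrofuran-2(3H)-one | C=C1C[C@H](c2cc(C(C)=O)ccc2O)OC1=O | intermediate
9 | (3aS,8bS)-7-acetyl-3-methylene-3a,8b-dihydrofuro[3,2-b]benzofuran-2(3H)-one (cis-fused) | C=C1C(=O)O[C@H]2c3cc(C(C)=O)ccc3O[C@@H]12 | intermediate
10 | iodomethane | CI | starting material
11 | acetic anhydride | CC(=O)OC(C)=O | starting material
12 | lithium 2-[(2S,3S)-5-acetyl-3-hydroxy-2,3-dihydrobenzofuran-2-yl]acrylate | [Li+].C=C(C(=O)[O-])[C@@H]1Oc2ccc(C(C)=O)cc2[C@@H]1O | intermediate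
13 | methyl 2-[(2S,3S)-5-acetyl-3-hydroxy-2,3-dihydrobenzofuran-2-yl]acrylate | C=C(C(=O)OC)[C@@H]1Oc2ccc(C(C)=O)cc2[C@@H]1O | intermediate
14 | methyl 2-[(2S,3S)-3-acetoxy-5-acetyl-2,3-dihydrobenzofuran-2-yl]acrylate | C=C(C(=O)OC)[C@@H]1Oc2ccc(C(C)=O)cc2[C@@H]1OC(C)=O | intermediate
15 | methyl 2-[(2S,3S)-3-acetoxy-5-[(1S)-1-hydroxyethyl]-2,3-dihydrobenzofuran-2-yl]acrylate | C=C(C(=O)OC)[C@@H]1Oc2ccc([C@H](C)O)cc2[C@@H]1OC(C)=O | intermediate
16 | angelic acid, (Z)-2-methylbut-2-enoic acid | C/C=C(/C)C(=O)O | starting material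
17 | (Z)-2-methylbut-2-enoic 2,4,6-trichlorobenzoic anhydride | C/C=C(/C)C(=O)OC(=O)c1c(Cl)cc(Cl)cc1Cl | intermediate
18 | methyl 2-[(2S,3S)-3-acetoxy-5-[(1S)-1-{[(Z)-2-methylbut-2-enoyl]oxy}ethyl]-2,3-dihydrobenzofuran-2-yl]acrylate | C=C(C(=O)OC)[C@@H]1Oc2ccc([C@H](C)OC(=O)/C(C)=C\C)cc2[C@@H]1OC(C)=O | target

**Totals**
Total step count: 6. Longest linear sequence: 6 steps (1 → 3 → 8 → 9 → 14 → 15 → 18).

**Three steps most likely to fail**

Step 2. The ortho-silyloxy group and the chelating carbonyls may lower rate or enantioselectivity of the chromium allylation. The fallback sets out from 3 and comes back at 8. The phenol is silylated (TBSCl, imidazole, DMF) to 5-acetyl-2-(tert-butyldimethylsilyloxy)benzaldehyde F1. An iridium-catalysed transfer-hydrogenative 2-(alkoxycarbonyl)allylation then replaces the organochromium addition: [Ir(cod)Cl]2, the SEGPHOS antipode that gives the (R)-carbinol, 4-cyano-3-nitrobenzoic acid, Cs2CO3, isopropanol as reductant, THF, 60 °C, with methyl 2-{[(tert-butoxycarbonyl)oxy]methyl}acrylate as allyl donor. This gives methyl (4R)-4-[5-acetyl-2-(tert-butyldimethylsilyloxy)phenyl]-4-hydroxy-2-methylenebutanoate F2. TBAF/AcOH and then TsOH·H2O remove the silyl group and lactonise to 8.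

Step 3. This is the proposed new step; the electron-poor 1,1-disubstituted alkene may resist C–H cleavage, or palladium hydride may isomerise it into the ring. The fallback uses known chemistry, sets out from 8 and comes back at 9. The phenol is acetylated (Ac2O, pyridine) to 4-acetyl-2-[(2R)-4-methylene-5-oxotetrahydrofuran-2-yl]phenyl acetate F3. Bromine (CH2Cl2, 0 °C) adds to the exocyclic alkene to give 4-acetyl-2-[(2R)-4-bromo-4-(bromomethyl)-5-oxotetrahydrofuran-2-yl]phenyl acetate F4. K2CO3 in methanol at 0 °C cleaves the aryl acetate and eliminates HBr to the butenolide (5R)-5-(5-acetyl-2-hydroxyphenyl)-3-(bromomethyl)furan-2(5H)-one F5, whose phenoxide closes at once by conjugate addition and bromide loss (SN2') to 9, again necessarily cis-fused. The C–O bond is thus made by addition–elimination on a pre-oxidised allylic bromide and not by C–H activation. The weak point is the base-labile γ-hydrogen of F5, so it is generated cold and only with the internal nucleophile already free.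

Step 6. Angelates isomerise to tiglates when the acyl group is activated, and the p-alkoxybenzylic centre is sensitive to heat and acid. The fallback sets out from 14 and comes back at 18. The ketone is reduced with the mirror-image catalyst RuCl[(R,R)-TsDPEN](p-cymene) in HCO2H/Et3N to methyl 2-[(2S,3S)-3-acetoxy-5-[(1R)-1-hydroxyethyl]-2,3-dihydrobenzofuran-2-yl]acrylate F6. A Mitsunobu reaction with 16 (PPh3 and DIAD premixed at −20 °C in toluene, then F6 and 16) lets the angelate oxygen displace the activated hydroxyl with inversion to the (1S)-ester 18. Angelic acid is never turned into an acylating agent, so the (Z) geometry cannot be lost; the remaining risk is partial ionisation of the benzylic oxyphosphonium, which low temperature and toluene suppress.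

**Further compounds**
F1 | step 2 | 5-acetyl-2-(tert-butyldimethylsilyloxy)benzaldehyde | CC(=O)c1ccc(O[Si](C)(C)C(C)(C)C)c(C=O)c1
F2 | step 2 | methyl (4R)-4-[5-acetyl-2-(tert-butyldimethylsilyloxy)phenyl]-4-hydroxy-2-methylenebutanoate | C=C(C[C@@H](O)c1cc(C(C)=O)ccc1O[Si](C)(C)C(C)(C)C)C(=O)OC
F3 | step 3 | 4-acetyl-2-[(2R)-4-methylene-5-oxotetrahydrofuran-2-yl]phenyl acetate | C=C1C[C@H](c2cc(C(C)=O)ccc2OC(C)=O)OC1=O
F4 | step 3 | 4-acetyl-2-[(2R)-4-bromo-4-(bromomethyl)-5-oxotetrahydrofuran-2-yl]phenyl acetate (both C4 epimers) | BrCC1(Br)C[C@H](c2cc(C(C)=O)ccc2OC(C)=O)OC1=O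
F5 | step 3 | (5R)-5-(5-acetyl-2-hydroxyphenyl)-3-(bromomethyl)furan-2(5H)-one | BrCC1=C[C@H](c2cc(C(C)=O)ccc2O)OC1=O
F6 | step 6 | methyl 2-[(2S,3S)-3-acetoxy-5-[(1R)-1-hydroxyethyl]-2,3-dihydrobenzofuran-2-yl]acrylate | C=C(C(=O)OC)[C@@H]1Oc2ccc([C@@H](C)O)cc2[C@@H]1OC(C)=O
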